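**Retrosynthetic overview**

1. Kuraridin comes from a protected chalcone (three MOM ethers, SiEt3 on C-3 of ring B) by one mild acid step. No ring of the target is built: rings A and B are bought as benzenes, and the only ring closure is a transient four-membered oxete inside the key step.
2. Key disconnection: the bond between Cβ of the enone and C-1 of ring B. It is made together with the C-2–O bond of ring B and the Cα=Cβ double bond, by a three-component union of a ring-B aryne (C-1≡C-2, SiEt3 on C-3, OMOM on C-4), DMF (supplies Cβ and the C-2 oxygen) and the lithium enolate of the ring-A methyl ketone.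
3. Enabling feature: ring B carries Cβ on C-1 and a phenolic oxygen on the neighbouring C-2, a salicyl-type ortho C,O pair that matches the two termini of an aryne inserted into a formamide C=O. C-3 lies between O-2 and O-4, so a silyl director there leaves by ipso-protonation, and the ring-A ketone is enolisable only at its CH3 group.
4. The ring-A ketone comes from ortho-lithiation/acetylation of a symmetric 2-lavandulyl-5-methoxyresorcinol bis-MOM ether. That ether comes from Negishi coupling of the aryl iodide with the lavandulylzinc iodide, whose stereocentre is set by an oxazolidinone-controlled deconjugative alkylation.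
5. The aryne precursor comes from 4-bromoresorcinol by retro-Brook silyl migration (differentiates the two oxygens, places SiMe3), carbamate-directed ortho-silylation (places SiEt3) and triflation.

Key step: step 15

Remark on the chemistry: the lavandulyl centre is (R) in the target. The spatially identical acyl, alcohol, iodide and zinc precursors carry the descriptor (S), because the CIP priorities change when C=O, CH2–O, CH2–I or CH2–Zn is replaced by CH2–aryl.

**Route**

Step 1
Reactants: 1 (4S)-4-benzyl-1,3-oxazolidin-2-one; 2 3-methylbut-2-enoyl chloride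
Product: 4 (4S)-4-benzyl-3-(3-methylbut-2-enoyl)-1,3-oxazolidin-2-one, via lithium oxazolidinide 3 (not isolated)
Conditions: n-BuLi, THF, −78 °C; then 2, −78 → 0 °C
Reagents that add atoms: none
Why: N-acylation of the lithiated oxazolidinone by the acid chloride (nucleophilic acyl substitution), which does not touch the (4S) centre of the auxiliary.

Step 2
Reactants: 4 (4S)-4-benzyl-3-(3-methylbut-2-enoyl)-1,3-oxazolidin-2-one; 5 1-bromo-3-methylbut-2-ene
Product: 7 (4S)-4-benzyl-3-[(2S)-5-methyl-2-(prop-1-en-2-yl)hex-4-enoyl]-1,3-oxazolidin-2-one, via sodium dienolate 6 (not isolated)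
Conditions: NaN(SiMe3)2, THF, −78 °C; then 5, −78 → −30 °C
Reagents that add atoms: none
Why: Evans alkylation in its deconjugative form, in which γ-deprotonation gives the chelated (Z)-dienolate that is alkylated at the α-carbon on the face away from the benzyl group, so the auxiliary sets the (2S) centre (the later lavandulyl centre) while the isopropenyl group appears.

Step 3
Reactants: 7 (4S)-4-benzyl-3-[(2S)-5-methyl-2-(prop-1-en-2-yl)hex-4-enoyl]-1,3-oxazolidin-2-one
Product: 8 (2S)-5-methyl-2-(prop-1-en-2-yl)hex-4-en-1-ol
Conditions: LiBH4, MeOH (1 equiv), Et2O, 0 °C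
Reagents that add atoms: none
Why: hydride reduction of the exocyclic imide carbonyl (reductive removal of the auxiliary) under conditions that should neither epimerise the α-centre nor move the β,γ-double bond into conjugation.

Step 4
Reactants: 8 (2S)-5-methyl-2-(prop-1-en-2-yl)hex-4-en-1-ol
Product: 9 (3S)-3-(iodomethyl)-2,6-dimethylhepta-1,5-diene
Conditions: I2, PPh3, imidazole, CH2Cl2, 0 °C → rt
Reagents that add atoms: iodine, II
Why: Appel-type iodination, an SN2 displacement at the primary carbon that leaves the adjacent stereocentre and both alkenes untouched.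

Step 5
Reactants: 10 5-methoxybenzene-1,3-diol
Product: 11 1-methoxy-3,5-bis(methoxymethoxy)benzene
Conditions: MOMCl, i-Pr2NEt, CH2Cl2, 0 °C → rt
Reagents that add atoms: chloromethyl methyl ether, COCCl
Why: O-alkylation of both phenols (MOM acetal formation) gives a symmetric ether whose MOM groups later direct lithiation and come off with acid.

Step 6
Reactants: 11 1-methoxy-3,5-bis(methoxymethoxy)benzene
Product: 13 2-iodo-5-methoxy-1,3-bis(methoxymethoxy)benzene, via aryllithium 12 (not isolated)
Conditions: n-BuLi, THF, 0 °C; then I2, −78 °C → rt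
Reagents that add atoms: iodine, II
Why: directed ortho-metalation at the position flanked by the two chelating MOM ethers (favoured over the positions next to the weaker OMe director), followed by iodinolysis of the aryllithium.

Step 7
Reactants: 9 (3S)-3-(iodomethyl)-2,6-dimethylhepta-1,5-diene; 13 2-iodo-5-methoxy-1,3-bis(methoxymethoxy)benzene
Product: 15 5-methoxy-1,3-bis(methoxymethoxy)-2-[(2R)-5-methyl-2-(prop-1-en-2-yl)hex-4-en-1-yl]benzene, via alkylzinc iodide 14 (not isolated)
Conditions: Zn dust (activated), LiCl, THF, 40 °C; then 13, Pd(OAc)2 (3 mol %), SPhos (6 mol %), THF, 50 °C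
Reagents that add atoms: none
Why: Negishi coupling (zinc insertion into the primary C–I bond, then Pd/SPhos-catalysed sp3–sp2 coupling suited to doubly ortho-substituted electron-rich aryl iodides), in which the stereocentre β to the metal is not involved and its descriptor becomes R only through the change of CIP priorities.

Step 8
Reactants: 15 5-methoxy-1,3-bis(methoxymethoxy)-2-[(2R)-5-methyl-2-(prop-1-en-2-yl)hex-4-en-1-yl]benzene
Product: 17 1-{6-methoxy-2,4-bis(methoxymethoxy)-3-[(2R)-5-methyl-2-(prop-1-en-2-yl)hex-4-en-1-yl]phenyl}ethan-1-one, via aryllithium 16 (not isolated)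
Conditions: n-BuLi, TMEDA, THF, 0 °C; then MeC(O)N(OMe)Me, −78 → 0 °C; aq. NH4Cl
Reagents that add atoms: N-methoxy-N-methylacetamide, CC(=O)N(C)OC
Why: directed ortho-metalation at the only ring C–H type left (between OMOM and OMe, both positions equivalent by symmetry) and acylation with the Weinreb amide, whose chelated tetrahedral adduct prevents over-addition.

Step 9
Reactants: 18 4-bromobenzene-1,3-diol
Product: 19 1-bromo-2,4-bis(trimethylsilyloxy)benzene
Conditions: HN(SiMe3)2, THF, reflux
Reagents that add atoms: hexamethyldisilazane, C[Si](C)(C)N[Si](C)(C)C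
Why: O-silylation of both phenols by the silazane with loss of ammonia prepares the ortho-bromoaryl silyl ether needed for the retro-Brook step.

Step 10
Reactants: 19 1-bromo-2,4-bis(trimethylsilyloxy)benzene
Product: 23 5-hydroxy-2-(trimethylsilyl)phenyl diethylcarbamate, via aryllithium 20 (not isolated), via lithium phenoxide 21 (not isolated), via silyl ether carbamate 22 (not isolated)
Conditions: n-BuLi, THF, −78 °C → rt; then ClC(O)NEt2, 0 °C → rt; then MeOH, K2CO3 (cat.), 0 °C
Reagents that add atoms: diethylcarbamoyl chloride, CCN(CC)C(Cl)=O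
Why: bromine–lithium exchange followed by [1,3] retro-Brook rearrangement moves SiMe3 onto carbon only from the oxygen ortho to lithium, which differentiates the two oxygens, after which the freed phenoxide is O-carbamoylated and the remaining labile aryl O–SiMe3 bond is methanolysed.

Step 11
Reactants: 23 5-hydroxy-2-(trimethylsilyl)phenyl diethylcarbamate
Product: 24 5-(methoxymethoxy)-2-(trimethylsilyl)phenyl diethylcarbamate
Conditions: MOMCl, i-Pr2NEt, CH2Cl2, 0 °C → rt
Reagents that add atoms: chloromethyl methyl ether, COCCl
Why: O-alkylation of the free phenol (MOM acetal formation), to which the carbamate and the aryl–SiMe3 bond are inert.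

Step 12
Reactants: 24 5-(methoxymethoxy)-2-(trimethylsilyl)phenyl diethylcarbamate
Product: 26 3-(methoxymethoxy)-2-(triethylsilyl)-6-(trimethylsilyl)phenyl diethylcarbamate, via aryllithium 25 (not isolated)
Conditions: s-BuLi, TMEDA, THF, −78 °C; then Et3SiCl, −78 °C → rt
Reagents that add atoms: chlorotriethylsilane, CC[Si](Cl)(CC)CC
Why: directed ortho-metalation at the position between carbamate and MOM ether (cooperating directors, the other carbamate-ortho position being blocked by SiMe3) and C-silylation at −78 °C, below the onset of the anionic ortho-Fries rearrangement.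

Step 13
Reactants: 26 3-(methoxymethoxy)-2-(triethylsilyl)-6-(trimethylsilyl)phenyl diethylcarbamate
Product: 27 3-(methoxymethoxy)-2-(triethylsilyl)-6-(trimethylsilyl)phenol
Conditions: LiAlH4, THF, reflux; aq. NaOH work-up
Reagents that add atoms: none
Why: hydride attack at the carbamate carbonyl releases the phenoxide (reductive carbamate cleavage, the carbamoyl part ending as the N-methylamine) without touching the MOM ether or the aryl–silicon bonds.

Step 14
Reactants: 27 3-(methoxymethoxy)-2-(triethylsilyl)-6-(trimethylsilyl)phenol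
Product: 29 3-(methoxymethoxy)-2-(triethylsilyl)-6-(trimethylsilyl)phenyl trifluoromethanesulfonate, via lithium phenoxide 28 (not isolated)
Conditions: n-BuLi (1.0 equiv), Et2O, −78 → 0 °C; then Tf2O, −78 °C
Reagents that add atoms: trifluoromethanesulfonic anhydride, O=S(=O)(OS(=O)(=O)C(F)(F)F)C(F)(F)F
Why: O-sulfonylation of the hindered lithium phenoxide with the small, highly reactive anhydride gives the ortho-silylaryl triflate that serves as a fluoride-triggered aryne precursor.

Step 15
Reactants: 29 3-(methoxymethoxy)-2-(triethylsilyl)-6-(trimethylsilyl)phenyl trifluoromethanesulfonate; 30 N,N-dimethylformamide; 17 1-{6-methoxy-2,4-bis(methoxymethoxy)-3-[(2R)-5-methyl-2-(prop-1-en-2-yl)hex-4-en-1-yl]phenyl}ethan-1-one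
Product: 35 (2E)-3-[2-hydroxy-4-(methoxymethoxy)-3-(triethylsilyl)phenyl]-1-{6-methoxy-2,4-bis(methoxymethoxy)-3-[(2R)-5-methyl-2-(prop-1-en-2-yl)hex-4-en-1-yl]phenyl}prop-2-en-1-one, via aryne 31 (not isolated), via aminobenzoxete 32 (not isolated), via lithium enolate 33 (not isolated), via Mannich adduct 34 (not isolated)
Conditions: 29 (1.5 equiv), CsF (3 equiv), DMF (30, solvent), 0 °C → rt; then enolate 33 [from 17, LiN(SiMe3)2, THF, −78 °C] added at −40 °C → rt; then 60 °C; aq. NH4Cl
Reagents that add atoms: none
Why: Proposed new method: fluoride removes the SiMe3 group of 29 (the bulkier SiEt3 group should stay) and triflate leaves, giving aryne 31, whose C-2 terminus beside the σ-donating C–SiEt3 group is the flatter, more electrophilic carbon, so the small carbonyl oxygen of DMF 30 bonds there and the aryl anion that develops at C-1, remote from silicon, closes on the iminium carbon. This stepwise formal [2+2] addition (4-exo-trig closure of the transient four-membered oxete ring) gives aminobenzoxete 32, which is in equilibrium with its ring-opened ortho-quinone methide iminium–phenoxide form, and the lithium enolate 33 (enolisable only at the acetyl CH3), added once the aryne is spent, attacks the iminium carbon in a Mannich-type addition to give 34. Loss of dimethylamine by E1cB elimination on warming should then deliver the conjugated (E)-enone, so one operation forms the C-1(ring B)–Cβ bond, the C-2–O bond and the Cα=Cβ double bond. The closest known reaction type is the three-component coupling of arynes, DMF and active methylene compounds (coumarin and 2H-chromene syntheses) together with the sequential trapping of aryne–formamide adducts by organozinc reagents, extended here to a monoketone enolate and a 3-silyl-4-alkoxybenzyne, with the addition of small heteroatom nucleophiles to 3-silylbenzynes at the carbon next to silicon as regiochemical precedent. The only new stereocentre (the amino-bearing carbon of 32 and 34) is uncontrolled and is destroyed in the elimination, and the E geometry is the thermodynamic outcome. The step needs regioselectivity, secured by the silyl group beside the triple bond (the OMOM group on C-4 is one position further away and is expected to have only a small influence), and chemoselectivity for DMF over the enolate as first aryne partner, secured by DMF as solvent and by adding the enolate only after aryne generation is complete.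

Step 16
Reactants: 35 (2E)-3-[2-hydroxy-4-(methoxymethoxy)-3-(triethylsilyl)phenyl]-1-{6-methoxy-2,4-bis(methoxymethoxy)-3-[(2R)-5-methyl-2-(prop-1-en-2-yl)hex-4-en-1-yl]phenyl}prop-2-en-1-one
Product: 36 kuraridin, (2E)-1-{2,4-dihydroxy-6-methoxy-3-[(2R)-5-methyl-2-(prop-1-en-2-yl)hex-4-en-1-yl]phenyl}-3-(2,4-dihydroxyphenyl)prop-2-en-1-one
Conditions: HCl (3 M aq), MeOH, rt
Reagents that add atoms: none
Why: acid-catalysed acetal exchange removes the three MOM ethers as dimethoxymethane and ipso-protodesilylation (electrophilic aromatic substitution with silicon as leaving group) clears C-3 of ring B, the position activated by its two flanking oxygens, under the dilute HCl/MeOH conditions used for MOM removal from prenylated 2'-hydroxychalcones, so the alkenes, the E-enone and the stereocentre should be left alone.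

**Compound list**

1 | (4S)-4-benzyl-1,3-oxazolidin-2-one | O=C1N[C@@H](Cc2ccccc2)CO1 | starting material
2 | 3-methylbut-2-enoyl chloride | CC(C)=CC(Cl)=O | starting material
3 | lithium (4S)-4-benzyl-2-oxo-1,3-oxazolidin-3-ide | [Li]N1[C@@H](Cc2ccccc2)COC1=O | intermediate
4 | (4S)-4-benzyl-3-(3-methylbut-2-enoyl)-1,3-oxazolidin-2-one | CC(C)=CC(=O)N1[C@@H](Cc2ccccc2)COC1=O | intermediate
5 | 1-bromo-3-methylbut-2-ene | CC(C)=CCBr | starting material
6 | sodium (Z)-dienolate of 4 | C=C(C)/C=C(\O[Na])N1[C@@H](Cc2ccccc2)COC1=O | intermediate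
7 | (4S)-4-benzyl-3-[(2S)-5-methyl-2-(prop-1-en-2-yl)hex-4-enoyl]-1,3-oxazolidin-2-one | C=C(C)[C@H](CC=C(C)C)C(=O)N1[C@@H](Cc2ccccc2)COC1=O | intermediate
8 | (2S)-5-methyl-2-(prop-1-en-2-yl)hex-4-en-1-ol | C=C(C)[C@H](CC=C(C)C)CO | intermediate
9 | (3S)-3-(iodomethyl)-2,6-dimethylhepta-1,5-diene | C=C(C)[C@H](CC=C(C)C)CI | intermediate
10 | 5-methoxybenzene-1,3-diol | COc1cc(O)cc(O)c1 | starting material
11 | 1-methoxy-3,5-bis(methoxymethoxy)benzene | COCOc1cc(OC)cc(OCOC)c1 | intermediate
12 | [4-methoxy-2,6-bis(methoxymethoxy)phenyl]lithium | COCOc1cc(OC)cc(OCOC)c1[Li] | intermediate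
13 | 2-iodo-5-methoxy-1,3-bis(methoxymethoxy)benzene | COCOc1cc(OC)cc(OCOC)c1I | intermediate
14 | [(2S)-5-methyl-2-(prop-1-en-2-yl)hex-4-en-1-yl]zinc iodide | C=C(C)[C@H](CC=C(C)C)C[Zn]I | intermediate
15 | 5-methoxy-1,3-bis(methoxymethoxy)-2-[(2R)-5-methyl-2-(prop-1-en-2-yl)hex-4-en-1-yl]benzene | C=C(C)[C@H](CC=C(C)C)Cc1c(OCOC)cc(OC)cc1OCOC | intermediate
16 | aryllithium of 15, lithiated between OMOM and OMe | C=C(C)[C@H](CC=C(C)C)Cc1c(OCOC)cc(OC)c([Li])c1OCOC | intermediate
17 | 1-{6-methoxy-2,4-bis(methoxymethoxy)-3-[(2R)-5-methyl-2-(prop-1-en-2-yl)hex-4-en-1-yl]phenyl}ethan-1-one | C=C(C)[C@H](CC=C(C)C)Cc1c(OCOC)cc(OC)c(C(C)=O)c1OCOC | intermediate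
18 | 4-bromobenzene-1,3-diol | Oc1ccc(Br)c(O)c1 | starting material
19 | 1-bromo-2,4-bis(trimethylsilyloxy)benzene | C[Si](C)(C)Oc1ccc(Br)c(O[Si](C)(C)C)c1 | intermediate
20 | [2,4-bis(trimethylsilyloxy)phenyl]lithium | C[Si](C)(C)Oc1ccc([Li])c(O[Si](C)(C)C)c1 | intermediate
21 | lithium 2-(trimethylsilyl)-5-(trimethylsilyloxy)phenolate | C[Si](C)(C)Oc1ccc([Si](C)(C)C)c(O[Li])c1 | intermediate
22 | 2-(trimethylsilyl)-5-(trimethylsilyloxy)phenyl diethylcarbamate | CCN(CC)C(=O)Oc1cc(O[Si](C)(C)C)ccc1[Si](C)(C)C | intermediate
23 | 5-hydroxy-2-(trimethylsilyl)phenyl diethylcarbamate | CCN(CC)C(=O)Oc1cc(O)ccc1[Si](C)(C)C | intermediate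
24 | 5-(methoxymethoxy)-2-(trimethylsilyl)phenyl diethylcarbamate | CCN(CC)C(=O)Oc1cc(OCOC)ccc1[Si](C)(C)C | intermediate
25 | aryllithium of 24, lithiated between carbamate and OMOM | CCN(CC)C(=O)Oc1c([Li])c(OCOC)ccc1[Si](C)(C)C | intermediate
26 | 3-(methoxymethoxy)-2-(triethylsilyl)-6-(trimethylsilyl)phenyl diethylcarbamate | CCN(CC)C(=O)Oc1c([Si](CC)(CC)CC)c(OCOC)ccc1[Si](C)(C)C | intermediate
27 | 3-(methoxymethoxy)-2-(triethylsilyl)-6-(trimethylsilyl)phenol | COCOc1ccc([Si](C)(C)C)c(O)c1[Si](CC)(CC)CC | intermediate
28 | lithium 3-(methoxymethoxy)-2-(triethylsilyl)-6-(trimethylsilyl)phenolate | COCOc1ccc([Si](C)(C)C)c(O[Li])c1[Si](CC)(CC)CC | intermediate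
29 | 3-(methoxymethoxy)-2-(triethylsilyl)-6-(trimethylsilyl)phenyl trifluoromethanesulfonate | COCOc1ccc([Si](C)(C)C)c(OS(=O)(=O)C(F)(F)F)c1[Si](CC)(CC)CC | intermediate
30 | N,N-dimethylformamide | CN(C)C=O | starting material
31 | 4-(methoxymethoxy)-3-(triethylsilyl)benzyne | COCOC1=C([Si](CC)(CC)CC)C#CC=C1 | intermediate
32 | N,N-dimethyl-5-(methoxymethoxy)-6-(triethylsilyl)-2H-benzo[b]oxet-2-amine (ring-closed form of the ortho-quinone methide iminium phenoxide) | CN(C)C1Oc2c([Si](CC)(CC)CC)c(OCOC)ccc21 | intermediate
33 | lithium enolate of 17 | C=C(C)[C@H](CC=C(C)C)Cc1c(OCOC)cc(OC)c(C(=C)O[Li])c1OCOC | intermediate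
34 | lithium phenolate of the β-(dimethylamino) ketone (Mannich adduct, amino-bearing carbon unassigned) | C=C(C)[C@H](CC=C(C)C)Cc1c(OCOC)cc(OC)c(C(=O)CC(N(C)C)c2ccc(OCOC)c([Si](CC)(CC)CC)c2O[Li])c1OCOC | intermediate
35 | (2E)-3-[2-hydroxy-4-(methoxymethoxy)-3-(triethylsilyl)phenyl]-1-{6-methoxy-2,4-bis(methoxymethoxy)-3-[(2R)-5-methyl-2-(prop-1-en-2-yl)hex-4-en-1-yl]phenyl}prop-2-en-1-one | C=C(C)[C@H](CC=C(C)C)Cc1c(OCOC)cc(OC)c(C(=O)/C=C/c2ccc(OCOC)c([Si](CC)(CC)CC)c2O)c1OCOC | intermediate
36 | kuraridin | C=C(C)[C@H](CC=C(C)C)Cc1c(O)cc(OC)c(C(=O)/C=C/c2ccc(O)cc2O)c1O | target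

**Step count and risks**

Total step count: 16. Longest linear sequence: 8 steps (steps 1–4, 7, 8, 15, 16; the aryne branch, steps 9–16, is equally long).

Steps most likely to fail:

Step 15 (the step that bears the label). The formamide oxygen may add to the aryne carbon remote from silicon if the bulk of SiEt3 outweighs the distortion effect. Fluoride may attack SiEt3 in place of SiMe3. The aminobenzoxete may be consumed by a second aryne or by self-condensation before the enolate arrives, the enolate may add to residual aryne, and the amine elimination may stall at the Mannich stage. The fallback uses known chemistry and sets out from ketone 17. Commercial 2,4-dihydroxybenzaldehyde is converted with MOMCl and K2CO3 in acetone into 2,4-bis(methoxymethoxy)benzaldehyde F1. Claisen–Schmidt condensation of 17 with F1 (KOH, EtOH/H2O, rt; aldol addition and dehydration) gives the tetrakis-MOM chalcone F2. Treating F2 under the acid conditions of step 16 brings the route back at the target 36.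

Step 16. The free 2'-hydroxyl may close onto the enone under acid (oxa-Michael closure to the flavanone), phenols may cyclise onto the protonated lavandulyl alkenes, and ipso-protodesilylation may lag behind acetal cleavage. The fallback sets out from 35 and avoids Brønsted acid. Fluoride-induced protodesilylation ortho to the phenoxide (Bu4NF, wet THF, 0 °C → rt) gives the silicon-free tris-MOM chalcone F3. The MOM ethers of F3 are then exchanged under non-protic conditions (Me3SiOTf, 2,2'-bipyridyl, CH2Cl2, 0 °C) to give the tetrakis(trimethylsilyl) ether F4. Addition of water hydrolyses the aryl silyl ethers of F4, so the route comes back at 36.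

Step 7. Oxidative addition and transmetalation may be slow at the doubly ortho-substituted, electron-rich aryl iodide, so that β-hydride elimination and chain isomerisation of the β-branched alkyl–palladium intermediate take over. Radical rearrangement of the homoallylic system during zinc insertion is a further risk. The fallback reverses the polarity and sets out from 11 and 9. Aryllithium 12 (made from 11 as in step 6) is transmetalated with MgBr2 to the aryl Grignard reagent F5. F5 is alkylated by iodide 9 under copper catalysis (Li2CuCl4, THF/NMP, 0 °C → rt; Kochi-type sp2–sp3 coupling), which brings the route back at 15.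

**Further compounds**

F1 | step 15 | 2,4-bis(methoxymethoxy)benzaldehyde | COCOc1ccc(C=O)c(OCOC)c1
F2 | step 15 | (2E)-3-[2,4-bis(methoxymethoxy)phenyl]-1-{6-methoxy-2,4-bis(methoxymethoxy)-3-[(2R)-5-methyl-2-(prop-1-en-2-yl)hex-4-en-1-yl]phenyl}prop-2-en-1-one | C=C(C)[C@H](CC=C(C)C)Cc1c(OCOC)cc(OC)c(C(=O)/C=C/c2ccc(OCOC)cc2OCOC)c1OCOC
F3 | step 16 | (2E)-3-[2-hydroxy-4-(methoxymethoxy)phenyl]-1-{6-methoxy-2,4-bis(methoxymethoxy)-3-[(2R)-5-methyl-2-(prop-1-en-2-yl)hex-4-en-1-yl]phenyl}prop-2-en-1-one | C=C(C)[C@H](CC=C(C)C)Cc1c(OCOC)cc(OC)c(C(=O)/C=C/c2ccc(OCOC)cc2O)c1OCOC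
F4 | step 16 | tetrakis(trimethylsilyl) ether of kuraridin | C=C(C)[C@H](CC=C(C)C)Cc1c(O[Si](C)(C)C)cc(OC)c(C(=O)/C=C/c2ccc(O[Si](C)(C)C)cc2O[Si](C)(C)C)c1O[Si](C)(C)C
F5 | step 7 | [4-methoxy-2,6-bis(methoxymethoxy)phenyl]magnesium bromide | COCOc1cc(OC)cc(OCOC)c1[Mg]Br
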